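C1 = ester carbon, ring = C8–C12, C20 = methyl. Target 25 ⇒ (PMB removal) 24 ⇒ chelation-controlled Mukaiyama aldol forming C7–C8 between bromo-siloxydiene 14 (C8–C20) and aldehyde 22 (C1–C7), whose C5 and C6 come from 2-deoxy-D-ribose.
14 ⇒ bromoenone 13 ⇒ (epoxide, then HBr) enone 10. The molecule has one ring, the cyclopentenone C8–C12, and it is built in a single operation.
Key disconnection: C9–C10 and C11–C12 are made together from the alkyne Me3Si–C≡CH (C10, C11) and a three-carbon unit C9–C8–C12.
Enabling feature: the C9 carbonyl and the C12 carbinol stand 1,3 across C8, so the ring hides a β-keto acid. Locked as the enol ketal (1,3-dioxin-4-one 7, spiro to menthone), this unit has no acidic C8–H, keeps O12 on C12, makes C12 an enoate β-carbon and C9 an acyl donor, and lets the terpene steer C12.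
7 ⇐ (3Z,6Z)-nonadienol (C12–C20) + Meldrum's acid (C8, C9) + menthone (temporary ring, expelled in the key step).

Key step: step 4

Assumption: the anomeric centres of 16–18 are mixtures and are written without a descriptor, because this centre is lost in step 11.

Step 1
Reactants: 1 (3Z,6Z)-nona-3,6-dien-1-ol
Product: 2 (3Z,6Z)-nona-3,6-dienoic acid
Conditions: TEMPO (cat.), PhI(OAc)2 (2.2 equiv), MeCN–H2O, 0 to 23 °C
Reagents that add atoms: water, O
Why: Oxoammonium (TEMPO) oxidation runs through the aldehyde hydrate under almost neutral conditions, so the Z-alkenes should stay in place and the β,γ-double bond should not move into conjugation.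

Step 2
Reactants: 2 (3Z,6Z)-nona-3,6-dienoic acid; 3 Meldrum's acid
Product: 4 5-[(3Z,6Z)-1-hydroxynona-3,6-dienylidene] Meldrum's acid
Conditions: DCC, DMAP (cat.), CH2Cl2, 0 °C
Reagents that add atoms: none
Why: Carbodiimide-mediated C-acylation of Meldrum's acid gives the fully enolised acyl derivative, which joins C8 and C9 to C12 without strong base.

Step 3
Reactants: 4 acyl Meldrum's acid; 5 menthone, whichever enantiomer leads to the 12S series
Product: 7 trans-7-isopropyl-10-methyl-2-[(2Z,5Z)-octa-2,5-dien-1-yl]-1,5-dioxaspiro[5.5]undec-2-en-4-one, via acylketene 6 (not isolated)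
Conditions: 5 (4 equiv), toluene, 110 °C; chromatography
Reagents that add atoms: none
Why: Thermal loss of acetone and CO2 gives the acylketene, which the menthone carbonyl traps in a hetero-[4+2] cycloaddition; because this cycloaddition is reversible at 110 °C, the spiro centre equilibrates and the ketal with O12 trans to the isopropyl group is collected by chromatography.

Step 4
Reactants: 7 spiro dioxinone; 8 ethynyltrimethylsilane
Product: 10 (S)-4-hydroxy-4-[(2Z,5Z)-octa-2,5-dien-1-yl]cyclopent-2-en-1-one, via silyl enone 9 (not isolated)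
Conditions: Ni(cod)2 (10 mol %), PBu3 (20 mol %), Et3B (3 equiv), THF–MeOH 8:1, 50 °C; then Bu4NF, AcOH, 0 °C
Reagents that add atoms: none
Why: Proposed new method: zerovalent nickel should bind 8 and the only electron-poor alkene of 7 (C8=C12, activated by Et3B at the C9 carbonyl) and couple them oxidatively, the CH terminus C11 bonding to C12 while nickel stays on the silyl-bearing C10; MeOH then protonates the nickel enolate at C8, the alkenyl–nickel bond adds to the acylal carbonyl C9, the tetrahedral intermediate collapses with loss of menthone (which uncovers O12), and Et3B (ethyl transfer, β-hydride elimination, reductive elimination) returns divalent nickel to the zerovalent state. The closest known reaction type is the nickel-catalysed reductive [3+2] cycloaddition of aryl enoates or N-enoyl oxazolidinones with alkynes under Et3B/MeOH, supported by the nickel-catalysed annulation of salicylic acid ketals with alkynes in which the ketone is likewise expelled; what is new is a β-oxygenated, β,β-disubstituted enoate held in a 1,3-dioxin-4-one. The single ring (cyclopentenone C8–C12) closes by 5-exo-trig attack of C10 on C9=O through a bridged 2,4-dioxabicyclo[3.2.1]oct-6-ene alkoxide. The only new stereocentre, C12, is set when the C11–C12 bond forms, because the isopropyl-bearing carbon of the menthane ring covers one face of the flat dioxinone, so nickel and alkyne approach from the CH2 side, and the menthone enantiomer is selected to give 12S. The step needs regioselectivity (Me3Si keeps nickel on C10 and suppresses alkyne oligomerisation), chemoselectivity over the skipped Z,Z-diene (isolated alkenes do not enter the oxidative coupling), and C–C rather than C–O closure or β-alkoxide loss (the six-membered ring holds the C12–O bond out of line with the C8–Ni bond, and the protic medium frees C9 for attack). Buffered fluoride then replaces the α-silyl group by hydrogen in the same flask.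

Step 5
Reactants: 10 hydroxy enone
Product: 11 (4S)-2,3-epoxy-4-hydroxy-4-[(2Z,5Z)-octa-2,5-dien-1-yl]cyclopentan-1-one, epoxide oxygen cis to the hydroxyl
Conditions: 30 % H2O2, NaOH (cat.), MeOH, −20 °C
Reagents that add atoms: hydrogen peroxide, OO
Why: Weitz–Scheffer nucleophilic epoxidation touches only the enone and leaves the isolated alkenes alone, and hydroperoxide attacks C11 anti to the octadienyl chain (syn to OH), which sets two stereocentres that disappear again in step 6.

Step 6
Reactants: 11 epoxy ketone
Product: 13 (S)-2-bromo-4-hydroxy-4-[(2Z,5Z)-octa-2,5-dien-1-yl]cyclopent-2-en-1-one, via bromohydrin 12 (not isolated)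
Conditions: 48 % aq HBr (1.2 equiv), THF, 0 to 23 °C
Reagents that add atoms: hydrogen bromide, Br
Why: Bromide opens the protonated α,β-epoxy ketone by SN2 attack at C10 (α to the carbonyl and, unlike C11, not neopentyl), the β-hydroxy ketone then loses water under acid to give the 2-bromoenone, and cold dilute HBr should not add to the Z-alkenes.

Step 7
Reactants: 13 bromoenone
Product: 14 (S)-3-bromo-5-[(2Z,5Z)-octa-2,5-dien-1-yl]-2,5-bis(trimethylsilyloxy)cyclopenta-1,3-diene
Conditions: Me3SiOTf (2.4 equiv), Et3N, CH2Cl2, −20 to 0 °C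
Reagents that add atoms: trimethylsilyl triflate, C[Si](C)(C)OS(=O)(=O)C(F)(F)F
Why: Soft enolisation with silyl triflate and amine can deprotonate only at C8 and caps O12 in the same operation, and the quaternary C12 blocks hydrogen shifts and dimerisation of the diene.

Step 8
Reactants: 15 2-deoxy-D-ribose
Product: 16 methyl 2-deoxy-D-erythro-pentopyranoside
Conditions: HCl (cat.), MeOH, 23 °C, equilibrating
Reagents that add atoms: methanol, CO
Why: Fischer glycosidation under thermodynamic control favours the pyranoside, which ties up O7 in the ring and leaves only O5 and O6 free.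

Step 9
Reactants: 16 methyl pyranoside
Product: 17 methyl 2-deoxy-3,4-di-O-(4-methoxybenzyl)-D-erythro-pentopyranoside
Conditions: NaH, PMBCl, Bu4NI (cat.), DMF, 0 to 23 °C
Reagents that add atoms: 4-methoxybenzyl chloride, COc1ccc(CCl)cc1
Why: Williamson etherification places on O5 and O6 groups that can chelate magnesium in step 14 and are removed oxidatively at the end.

Step 10
Reactants: 17 bis-PMB glycoside
Product: 18 2-deoxy-3,4-di-O-(4-methoxybenzyl)-D-erythro-pentopyranose
Conditions: AcOH–H2O 4:1, 50 °C
Reagents that add atoms: water, O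
Why: Acetal hydrolysis of a 2-deoxy glycoside is fast enough in weak acid for the PMB ethers to survive.

Step 11
Reactants: 18 lactol; 19 methyl (triphenylphosphoranylidene)acetate
Product: 20 methyl (2E,5S,6R)-7-hydroxy-5,6-bis(4-methoxybenzyloxy)hept-2-enoate
Conditions: toluene, 80 °C
Reagents that add atoms: none
Why: The Wittig reaction of the stabilised ylide with the open-chain aldehyde form adds C1 and C2 and releases O7 as the only free hydroxyl.

Step 12
Reactants: 20 enoate
Product: 21 methyl (5S,6R)-7-hydroxy-5,6-bis(4-methoxybenzyloxy)heptanoate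
Conditions: H2 (1 atm), Pd/C, pyridine (0.5 equiv), MeOH, 23 °C
Reagents that add atoms: none
Why: Catalytic hydrogenation over amine-poisoned Pd/C saturates the enoate while hydrogenolysis of the benzylic ethers is suppressed.

Step 13
Reactants: 21 primary alcohol
Product: 22 methyl (5S,6S)-5,6-bis(4-methoxybenzyloxy)-7-oxoheptanoate
Conditions: TEMPO (cat.), PhI(OAc)2 (1.1 equiv), CH2Cl2, 23 °C
Reagents that add atoms: none
Why: Water-free oxoammonium oxidation stops at the aldehyde and is mild enough not to epimerise C6.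

Step 14
Reactants: 14 bromo-siloxydiene; 22 aldehyde
Product: 24 5,6-bis(4-methoxybenzyl) ether of the target (7S,8R,12S), via bis-silyl aldol 23 (not isolated)
Conditions: 22, MgBr2·OEt2 (3 equiv), CH2Cl2, −78 °C; 14, −78 to −30 °C; then 1 M HCl, THF, 0 °C
Reagents that add atoms: none
Why: In this chelation-controlled Mukaiyama aldol, MgBr2 ties the aldehyde oxygen to the C6 PMB ether in a five-membered chelate so that C8 attacks the face away from the C5 branch (C6/C7 syn, 7S), the open transition state favours the C7/C8 syn adduct, the diene reacts anti to the octadienyl chain on C12 (8R, also the more stable trans arrangement), and dilute acid then removes both Me3Si groups.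

Step 15
Reactants: 24 bis-PMB ether
Product: 25 target, methyl (5S,6S,7S)-7-{(1R,5S)-3-bromo-5-hydroxy-5-[(2Z,5Z)-octa-2,5-dien-1-yl]-2-oxocyclopent-3-en-1-yl}-5,6,7-trihydroxyheptanoate
Conditions: DDQ (2.6 equiv), CH2Cl2–pH 7 buffer 10:1, 0 °C
Reagents that add atoms: none
Why: Oxidative PMB cleavage in a wet, buffered medium is neutral, so the β-hydroxy ketone should neither eliminate nor epimerise and no benzylidene acetal should persist.

Compound list
1 | (3Z,6Z)-nona-3,6-dien-1-ol | CC/C=C\C/C=C\CCO | starting material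
2 | (3Z,6Z)-nona-3,6-dienoic acid | CC/C=C\C/C=C\CC(=O)O | intermediate
3 | Meldrum's acid | CC1(C)OC(=O)CC(=O)O1 | starting material
4 | 5-[(3Z,6Z)-1-hydroxynona-3,6-dienylidene] Meldrum's acid | CC/C=C\C/C=C\CC(O)=C1C(=O)OC(C)(C)OC1=O | intermediate
5 | menthone as a single enantiomer (the SMILES of 5, 7 and F1 omit the stereocentres of the menthane ring) | CC(C)C1CCC(C)CC1=O | starting material
6 | (5Z,8Z)-3-oxoundeca-1,5,8-trien-1-one (acylketene) | CC/C=C\C/C=C\CC(=O)C=C=O | intermediate
7 | trans-7-isopropyl-10-methyl-2-[(2Z,5Z)-octa-2,5-dien-1-yl]-1,5-dioxaspiro[5.5]undec-2-en-4-one, O12 trans to isopropyl | CC(C)C1CCC(C)CC12OC(=O)C=C(C/C=C\C/C=C\CC)O2 | intermediate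
8 | ethynyltrimethylsilane | C#C[Si](C)(C)C | starting material
9 | (S)-4-hydroxy-4-[(2Z,5Z)-octa-2,5-dien-1-yl]-2-(trimethylsilyl)cyclopent-2-en-1-one | CC/C=C\C/C=C\C[C@@]1(O)C=C([Si](C)(C)C)C(=O)C1 | intermediate
10 | (S)-4-hydroxy-4-[(2Z,5Z)-octa-2,5-dien-1-yl]cyclopent-2-en-1-one | CC/C=C\C/C=C\C[C@@]1(O)C=CC(=O)C1 | intermediate
11 | (4S)-2,3-epoxy-4-hydroxy-4-[(2Z,5Z)-octa-2,5-dien-1-yl]cyclopentan-1-one, epoxide cis to OH | CC/C=C\C/C=C\C[C@@]1(O)[C@@H]2O[C@@H]2C(=O)C1 | intermediate
12 | (4S)-2-bromo-3,4-dihydroxy-4-[(2Z,5Z)-octa-2,5-dien-1-yl]cyclopentan-1-one, Br trans to the C3 hydroxyl, hydroxyls cis | CC/C=C\C/C=C\C[C@@]1(O)[C@H](O)[C@@H](Br)C(=O)C1 | intermediate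
13 | (S)-2-bromo-4-hydroxy-4-[(2Z,5Z)-octa-2,5-dien-1-yl]cyclopent-2-en-1-one | CC/C=C\C/C=C\C[C@@]1(O)C=C(Br)C(=O)C1 | intermediate
14 | (S)-3-bromo-5-[(2Z,5Z)-octa-2,5-dien-1-yl]-2,5-bis(trimethylsilyloxy)cyclopenta-1,3-diene | CC/C=C\C/C=C\C[C@@]1(O[Si](C)(C)C)C=C(Br)C(O[Si](C)(C)C)=C1 | intermediate
15 | 2-deoxy-D-ribose | O=CC[C@H](O)[C@H](O)CO | starting material
16 | methyl 2-deoxy-D-erythro-pentopyranoside | COC1C[C@H](O)[C@H](O)CO1 | intermediate
17 | methyl 2-deoxy-3,4-di-O-(4-methoxybenzyl)-D-erythro-pentopyranoside | COC1C[C@H](OCc2ccc(OC)cc2)[C@H](OCc2ccc(OC)cc2)CO1 | intermediate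
18 | 2-deoxy-3,4-di-O-(4-methoxybenzyl)-D-erythro-pentopyranose | OC1C[C@H](OCc2ccc(OC)cc2)[C@H](OCc2ccc(OC)cc2)CO1 | intermediate
19 | methyl (triphenylphosphoranylidene)acetate | COC(=O)C=P(c1ccccc1)(c1ccccc1)c1ccccc1 | starting material
20 | methyl (2E,5S,6R)-7-hydroxy-5,6-bis(4-methoxybenzyloxy)hept-2-enoate | COC(=O)/C=C/C[C@H](OCc1ccc(OC)cc1)[C@H](OCc1ccc(OC)cc1)CO | intermediate
21 | methyl (5S,6R)-7-hydroxy-5,6-bis(4-methoxybenzyloxy)heptanoate | COC(=O)CCC[C@H](OCc1ccc(OC)cc1)[C@H](OCc1ccc(OC)cc1)CO | intermediate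
22 | methyl (5S,6S)-5,6-bis(4-methoxybenzyloxy)-7-oxoheptanoate | COC(=O)CCC[C@H](OCc1ccc(OC)cc1)[C@H](OCc1ccc(OC)cc1)C=O | intermediate
23 | 7,12-bis(trimethylsilyl) 5,6-bis(4-methoxybenzyl) ether of the target | CC/C=C\C/C=C\C[C@@]1(O[Si](C)(C)C)C=C(Br)C(=O)[C@@H]1[C@H](O[Si](C)(C)C)[C@@H](OCc2ccc(OC)cc2)[C@@H](OCc2ccc(OC)cc2)CCCC(=O)OC | intermediate
24 | 5,6-bis(4-methoxybenzyl) ether of the target | CC/C=C\C/C=C\C[C@@]1(O)C=C(Br)C(=O)[C@@H]1[C@H](O)[C@@H](OCc2ccc(OC)cc2)[C@@H](OCc2ccc(OC)cc2)CCCC(=O)OC | intermediate
25 | CNP0143456.1 | CC/C=C\C/C=C\C[C@@]1(O)C=C(Br)C(=O)[C@@H]1[C@H](O)[C@@H](O)[C@@H](O)CCCC(=O)OC | target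

Total step count: 15. Longest linear sequence: 9 (steps 1–7, 14, 15).

Steps most likely to fail

Step 4. The donor-substituted, β,β-disubstituted alkene may bind nickel too weakly for oxidative coupling. Nickel may instead insert into the acyl–oxygen bond and expel menthone before C12 is set, which would lose facial control, or it may close the ring through oxygen. A nickel hydride could also move the skipped diene into conjugation. The fallback sets out from 7, returns at 10, and makes the ring bonds one at a time by known reactions. Conjugate addition of lithium divinylcuprate (vinyllithium, CuI, Et2O, −78 °C) to 7 (made from the menthone enantiomer that furnishes the 12S adduct), anti to the isopropyl side, should give the vinyl dioxanone F1. MeNH(OMe)·HCl with i-PrMgCl then opens the acylal to the β-hydroxy Weinreb amide F2 and frees menthone. Excess vinylmagnesium bromide gives the hydroxy dienone F3. Ring-closing metathesis of its two terminal alkenes with the second-generation Grubbs catalyst gives 10.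

Step 14. Chelation may be incomplete, so that the wrong aldehyde face is attacked. The Lewis acid may strip PMB or silyl groups, and the aldol may undergo β-elimination. The fallback sets out from 14 and 22, returns at 24, and installs O7 through boron under catalyst control instead of through the aldol step. A BF3·OEt2-promoted aldol with acidic work-up, run without regard to C7, gives the epimeric aldols F4. MsCl/Et3N followed by DBU gives the (7E)-alkylidene cyclopentenone F5. Copper-catalysed asymmetric conjugate borylation (B2pin2, CuCl, NaOt-Bu, a chiral ferrocenyl diphosphine, MeOH) should add boron to C7 of the less hindered exocyclic enone and hydrogen to C8, giving the boronate F6. NaBO3 oxidation with retention gives 24.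

Step 6. Bromide may open the epoxide at C11 instead of C10, which leads into the 2-hydroxyenone series. Acid may also damage the tertiary alcohol or the side-chain alkenes. The fallback sets out from 10, returns at 13, and avoids the epoxide altogether. α-Iodination with I2/pyridine, which does not touch isolated alkenes, gives the iodoenone F7. Palladium-catalysed stannylation (Me3SnSnMe3, Pd(PPh3)4, toluene) gives the stannyl enone F8. Tin–bromine exchange with NBS at 0 °C gives 13.

Further compounds
F1 | step 4 | (2S)-7-isopropyl-10-methyl-2-[(2Z,5Z)-octa-2,5-dien-1-yl]-2-vinyl-1,5-dioxaspiro[5.5]undecan-4-one, methyl and O12 trans to isopropyl | CC(C)C1CCC(C)CC12OC(=O)C[C@](C=C)(C/C=C\C/C=C\CC)O2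
F2 | step 4 | (3S,5Z,8Z)-3-hydroxy-N-methoxy-N-methyl-3-vinylundeca-5,8-dienamide | CC/C=C\C/C=C\C[C@@](O)(C=C)CC(=O)N(C)OC
F3 | step 4 | (5S,7Z,10Z)-5-hydroxy-5-vinyltrideca-1,7,10-trien-3-one | CC/C=C\C/C=C\C[C@@](O)(C=C)CC(=O)C=C
F4 | step 14 | C7/C8-epimeric aldols of 24 (mixture) | CC/C=C\C/C=C\C[C@@]1(O)C=C(Br)C(=O)C1C(O)[C@@H](OCc2ccc(OC)cc2)[C@@H](OCc2ccc(OC)cc2)CCCC(=O)OC
F5 | step 14 | (7E)-7,8-didehydro-7-deoxy derivative of 24 | CC/C=C\C/C=C\C[C@@]1(O)C=C(Br)C(=O)/C1=C/[C@@H](OCc2ccc(OC)cc2)[C@@H](OCc2ccc(OC)cc2)CCCC(=O)OC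
F6 | step 14 | C7 pinacol boronate in place of the C7 hydroxyl of 24 | CC/C=C\C/C=C\C[C@@]1(O)C=C(Br)C(=O)[C@@H]1[C@H](B2OC(C)(C)C(C)(C)O2)[C@@H](OCc2ccc(OC)cc2)[C@@H](OCc2ccc(OC)cc2)CCCC(=O)OC
F7 | step 6 | (S)-4-hydroxy-2-iodo-4-[(2Z,5Z)-octa-2,5-dien-1-yl]cyclopent-2-en-1-one | CC/C=C\C/C=C\C[C@@]1(O)C=C(I)C(=O)C1
F8 | step 6 | (S)-4-hydroxy-4-[(2Z,5Z)-octa-2,5-dien-1-yl]-2-(trimethylstannyl)cyclopent-2-en-1-one | CC/C=C\C/C=C\C[C@@]1(O)C=C([Sn](C)(C)C)C(=O)C1
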